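You can't read a tank off a batch curve: a well-mixed tank has no clock, and fresh feed leaves beside old liquor. You need a rule that converts one into the other.

| setting | south | south-east | north-west | south-west | spring | noon | autumn | midnight |
|---|---|---|---|---|---|---|---|---|
| substrate | 0.25 M | 0.17 M | 0.38 M | 0.25 M | 0.25 M | 0.25 M | 0.25 M | 0.25 M (fed, over 2.00 d) |
| partner | 0.30 M | 0.30 M | 0.30 M | 0.15 M | 0.300 M | 0.300 M | 0.300 M | 0.300 M |
| remark | run made earlier | run made earlier | run made earlier | run made earlier | a single well-mixed tank run continuously and read at steady state, 2.5 d in it on average | everything together in a closed stirred flask, run for 2.5 d | a single well-mixed tank run continuously and read at steady state, 25.0 d in it on average | all but substrate at the start; substrate goes in evenly over 2.00 d, the run ends at 2.5 d |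
| time |  |  |  |  |  | 2.5 d |  | 2.5 d |

south run (percent of the substrate charged)

| time / d | open intermediate / % | target / % | substrate / % |
|---|---|---|---|
| 0.417 | 50 | 0 | 35 |
| 0.833 | 68 | 4 | 15 |
| 1.25 | 73 | 3 | 8 |
| 1.67 | 77 | 11 | 8 |
| 2.00 | 75 | 10 | 6 |
| 2.50 | 74 | 16 | 4 |

south-east run (percent of the substrate charged)

| time / h | open intermediate / % | target / % | substrate / % |
|---|---|---|---|
| 2.50 | 19 | 0 | 78 |
| 8.00 | 43 | 0 | 44 |
| 12.0 | 54 | 1 | 30 |
| 20.0 | 70 | 1 | 15 |
| 30.0 | 74 | 4 | 7 |
| 40.0 | 76 | 9 | 6 |

north-west run (percent of the substrate charged)

| time / h | open intermediate / % | target / % | substrate / % |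
|---|---|---|---|
| 2.50 | 19 | 0 | 77 |
| 8.00 | 44 | 0 | 45 |
| 12.0 | 51 | 1 | 29 |
| 20.0 | 66 | 2 | 14 |
| 30.0 | 73 | 4 | 8 |
| 40.0 | 75 | 11 | 5 |

south-west run (percent of the substrate charged)

| time / h | open intermediate / % | target / % | substrate / % |
|---|---|---|---|
| 3.00 | 19 | 0 | 73 |
| 5.00 | 31 | 3 | 59 |
| 10.0 | 48 | 0 | 37 |
| 20.0 | 67 | 1 | 13 |
| 40.0 | 79 | 4 | 5 |

(scatter of a reading: 1.5 percentage points)

- the stated concentrations are those of everything mixed, before any reaction; amounts are the same in each set-up
- the feed brings no volume worth counting
- the earlier runs were made in a closed, stirred flask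

- order of the set-ups by the amount of open intermediate at the outlet or at the end, in percent of the substrate put in, highest first (spring / noon / autumn / midnight)
- amount of open intermediate at the outlet or at the end, in percent of the substrate put in, spring
- amount of open intermediate at the outlet or at the end, in percent of the substrate put in, noon
- amount of open intermediate at the outlet or at the end, in percent of the substrate put in, autumn
- amount of open intermediate at the outlet or at the end, in percent of the substrate put in, midnight

1. Substrate falls by about the same fraction per hour at each charge in the early readings, so treat its early loss as first order.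
2. South holds 15% substrate at 0.833 d. That gives 0.439 d for the making time θ, the time substrate takes to fall by a factor e. It carries the scatter of one reading.
3. The second time is the stay, 2.5 d on average in spring. South at 2.50 d holds less target, 16%, than open intermediate, 74%, so over such a stay the main question is how much substrate has opened.
4. Balance the tank: feed in equals outflow plus reaction, so [substrate] over its feed value is 1/(1 + stay/θ).
5. The ratio stay/θ, the Damköhler number, is 5.69. My own reckoning therefore lets 14.9% of the substrate leave spring unreacted.
6. The forecast says noon > midnight > spring > autumn: spring 58% (50% to 65%), noon 74% (71% to 77%), autumn 30% (17% to 45%), midnight 71% (66% to 75%). For spring it reasons “about 15% substrate remains”.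
7. The flasks give noon > midnight > spring > autumn: spring 59.0%, noon 72.6%, autumn 25.7%, midnight 68.0%.

    substrate → open intermediate (k = 0.0828 /h)
    partner → second intermediate (k = 0.0162 /h)
    open intermediate + second intermediate → target (k = 0.0460 /M/h)
    2 open intermediate → homo product (k = 7.31 × 10⁻⁴ /M/h)
    substrate ⇌ dormant form (K = 0.680, k = 0.0295 /h)

The order turns on two things acting together, the reverse step from dormant form to substrate and the length of the run: without that reverse step noon gives 57.1% instead of 72.6%, and noon read at 25.0 d gives 5.99%. Spring's outlet carries 15.5% of the substrate, beside the 14.9% reckoned from θ = 0.439 d. Now take θ to midnight. Integrating steady feed minus [substrate]/θ over the dosing time t_f = 2.00 d gives (θ/t_f)(1 − e^(−t_f/θ)) = 21.7% of the charge. Midnight holds 22.2% of its substrate at 2.00 d.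

All runs come from a simulation on assumed constants, noise included.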